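- Friday's reading at 1.00 min and Saturday's at 0.333 min look alike, D 40.4% against 40.8% and L 51.4% against 52.0%, so the two runs seem to follow one curve on clocks of different speed.

| flask | D | X | Z | remark | time |
|---|---|---|---|---|---|
| Friday's | 0.034 M | 0.5 mol% | 75 µM | run made earlier |  |
| Saturday's | 0.075 M | 0.5 mol% | 75 µM | run made earlier |  |
| flask | 0.050 M | 0.5 mol% | 75 µM |  | 4.0 min |

| run | time / min | Q / % | D / % | L / % |
|---|---|---|---|---|
| Friday's | 0.333 | 2.0 | 58.0 | 40.3 |
| Friday's | 0.667 | 4.1 | 44.8 | 49.7 |
| Friday's | 1.00 | 7.3 | 40.4 | 51.4 |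
| Friday's | 2.00 | 16.2 | 34.6 | 48.0 |
| Friday's | 4.00 | 28.2 | 29.1 | 42.0 |
| Saturday's | 0.333 | 8.2 | 40.8 | 52.0 |
| Saturday's | 1.00 | 24.2 | 31.5 | 44.6 |
| Saturday's | 2.00 | 37.8 | 25.6 | 37.4 |
| Saturday's | 3.00 | 45.1 | 23.3 | 33.1 |
| Saturday's | 4.00 | 48.9 | 22.2 | 30.4 |

(readings scatter by 0.5 percentage points)

- the largest share of what was charged as D, at 4.0 min belongs to (L / D / Q)
- the largest share itself, whichever of these holds it, in percent of the D charged

- I read Z as a catalyst poison that takes one X each, and I freeze what stays: the working catalyst [X]w, charged [X] minus charged [Z].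
- First, what must be good in this flask: one per cent off the time shifts its place on the curve by one per cent, one per cent off the loading or [D] by 1.43 per cent, and one per cent off [Z] by 0.429 per cent, so the charges of X and D need more care than [Z].
- Now the number: [X]w is 95.0 µM on Friday, 300 µM on Saturday and 175 µM in this flask.
- This flask sits at 2.33 min, its equivalent time, which is its own time multiplied by its [X]w over Saturday's.
- Friday's 1.00 min scales the same way to 0.317 min, beside Saturday's reading at 0.333 min.
- Reading straight across between Saturday's readings at 2.00 min and 3.00 min, I reckon for this flask Q 40.2% and L 36.0%, so I commit to Q.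
- The forecast also names Q, at 38.5%, and says “Q leads narrowly”; my figure stands higher.
- This flask gives Q at 40.7%, with L at 34.8% and D at 24.5%.

    D + X ⇌ L + X, rate k1*[D]*[X] forward; the back reaction follows from the equilibrium constant (K = 1.45, k = 375 M⁻¹ s⁻¹)
    L + X ⇌ Q + X, rate k2*[X]*[L] forward; the back reaction follows from the equilibrium constant (K = 1.82, k = 34.0 M⁻¹ s⁻¹)
    X + Z → J (k = 40600 M⁻¹ s⁻¹)

- In this flask at 4.00 min, D and L relax towards each other with a half-life of 0.104 min by their step alone, far shorter than the 1.25 min of L and Q by their step alone. D and L keep pace as a pair while Q climbs from 27.0% at 2.00 min to 40.7% at 4.00 min, the point I placed at 2.33 min on Saturday's clock. A neighbour flask with 0.2 mol% of X keeps 25.0 µM working, so its 4.00 min scales to 0.333 min, beside Saturday's first reading with Q at 8.2%, and the neighbour ends with Q at 8.11%.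

The numbers in the tables come from a simulation from invented constants; scatter was added.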